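**The problem**

Target 15 is a symmetric dibenzyl ether: two identical, fully substituted benzene rings joined by a CH2–O–CH2 bridge. In each ring C1 carries the benzylic carbon C7, C2, C3 and C6 carry bromine, and C4 and C5 carry hydroxyl. There is no stereocentre, so the task is to place six substituents on a ring without positional error, twice. Electrophilic bromination of a 3,4-dioxygenated benzyl compound is not reliable for this: the third bromine must enter a ring already deactivated by two, and C1, para to the C4 oxygen, is open to ipso attack with loss of the side chain. Three groups limit late-stage chemistry: the free catechol (oxidised to the ortho-quinone by air under base and by many oxidants), the C–Br bonds (lost by hydrogenolysis or halogen–metal exchange) and the C7–O bonds, which lie para to the C4 hydroxyl, ionise through a para-quinone methide, exchange with alcohol solvents and are cut by BBr3. The ether therefore has to be closed last, from the free phenol, in a non-nucleophilic medium. The feature that opens a short route is the pair C1/C2: neighbouring carbons, one bearing carbon and one bearing bromine, flanked by C6–Br and C3–Br with both oxygens on the far side. This pair maps onto the triple bond of 3,6-dibromo-4,5-dimethoxybenzyne 9, whose mirror plane bisects the C1–C2 and C4–C5 bonds, so a carbon nucleophile and a bromine electrophile can be added across it with no regiochemical choice.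

**Retrosynthesis**

15 to 14. The two C7–O bonds of the bridge are cut to give two molecules of benzyl alcohol 14. Closing the ether before the phenols are freed is ruled out, because the demethylating agent would cleave a para-alkoxybenzyl ether. The forward reaction is an acid-catalysed dehydration through the para-quinone-methide-type cation. The fully substituted ring leaves no CH for C-alkylation, so only O-alkylation pathways exist, and alkylation of the hindered phenols is reversible.

14 to 12 (through 13). The two O–CH3 bonds are cut and the benzylic oxygen is traced back to that of dimethyl ether 12. Boron tribromide does both jobs, demethylating and converting CH2OH to CH2Br (13), and the para-hydroxybenzyl bromide is then hydrolysed in aqueous acetone. Methyl ethers are chosen because they must survive n-BuLi, strongly acidic iodination, Grignard reagents and peroxide.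

12 to 11. The C7–O bond is exchanged for a C7–Si bond (Tamao oxidation). The alkoxysilyl group lets C7 enter as a nucleophile in the key step and still become the benzylic oxygen afterwards.

11 to 5 and 7. The C1–C7 and C2–Br bonds are cut together, which leads to aryne 9, Grignard reagent 7 and an electrophilic bromine source. The neighbouring options, formylation or bromination of a dibromoveratrole, rely on electrophilic substitution of a deactivated ring. Here the positions are fixed by which halogens leave. Precursor 5 is a symmetric tetrahalide with no regiochemical information to lose. The forward reaction must expel iodide and not bromide from 8, and arylmagnesium 10 must keep its ortho bromide until it is quenched.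

5 to 3 to 1. The two C–I bonds are cut first: electrophilic iodination of 3 has only the two open positions, each para to a methoxy group. The two C–Br bonds are cut next: double directed ortho-lithiation of veratrole 1 puts them ortho to oxygen, where electrophilic bromination would not go. The order is fixed, because a lithiation next to iodine would trigger elimination.

7 to 6. The C–Mg bond comes from magnesium insertion into commercial chloromethylsilane 6.

**Roads not taken**

Alternative 1: Each ring is cut at C3–C4 and C5–C6. In the forward sense a tetraester made of two 3-substituted adipate arms joined by the CH2–O–CH2 bridge, tetraethyl 3,3'-[oxybis(methylene)]dihexanedioate A1, condenses twice per arm with diethyl oxalate A2 under NaOEt. The product is the bis(2,3-dioxocyclohexane-1,4-dicarboxylate) A3 in its enol form.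
- Merits: both rings come from cheap acyclic material in one operation, the vicinal oxygens arrive correctly placed from A2, and the ether bridge is present from the start in A1.
- Weak points: A3 is at the cyclohexadiene oxidation level and carries ester groups at C3 and C6, exactly where bromine must end up, and hydrogen at C2. After the key step A3 needs dehydrogenation, four ester hydrolyses with decarboxylation or bromodecarboxylation, and six C–Br bond formations. The HBr set free in those brominations threatens the para-hydroxybenzyl ether that the route was meant to preserve. The adipate arms of A1 can also close on themselves by Dieckmann condensation to five-membered rings before A2 is taken up, and A1 needs a synthesis of its own.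
- Comparison: this road avoids cryogenic organometallic chemistry and a late etherification, and that is a real point in its favour. The chosen plan sets against it an intact arene from the first step, no redox adjustment of the ring and a much shorter sequence.

Alternative 2: Each ring is cut at C2–C3 and C6–C1. Bis(3-bromoprop-2-yn-1-yl) ether A4 would take up two molecules of 2,5-dibromo-3,4-dimethoxythiophene 1,1-dioxide A5 by Diels–Alder addition and cheletropic loss of SO2. The product is bis(2,3,6-tribromo-4,5-dimethoxybenzyl) ether A6.
- Merits: this is the most convergent plan on paper. Both hexasubstituted rings, all six bromines and the ether are assembled in one step, and the symmetric diene A5 raises no regiochemical question.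
- Weak points: A5 is a donor-substituted thiophene dioxide of uncertain stability that would have to be made by oxidising an electron-rich thiophene. The bromoalkyne units of A4 are poor dienophiles for such a diene, so high temperatures, dimerisation of A5 and incomplete double addition are to be expected. The decisive point is that freeing the four phenols of A6 with BBr3 would cut both benzylic C–O bonds and deliver 13, so the pre-formed ether saves nothing and the endgame becomes that of the chosen plan.
- Comparison: in step count to a protected skeleton this road is better. The chosen plan offers bond-forming steps of established type on a benzene ring that already exists, and an endgame that expects ether cleavage and plans for it.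

Alternative 3: One C–O bond per ring is cut. Bis[2,3,5,6-tetrabromo-4-(methoxymethoxy)benzyl] ether A7 would undergo bromine–magnesium exchange with iPrMgCl·LiCl ortho to the MOM ether in each ring, then borylation with B(OMe)3 and alkaline H2O2 oxidation in the same flask. The product is bis[2,3,6-tribromo-5-hydroxy-4-(methoxymethoxy)benzyl] ether A8, and mild acid would convert A8 into 15.
- Merits: the ether is made early on robust, non-phenolic material, only one bond per ring is formed late, and the final deprotection of A8 is mild. These are real advantages over the last step of the chosen plan.
- Weak points: each ring of A7 offers two bromines next to the MOM ether and two next to the benzylic ether oxygen, and both oxygens can chelate magnesium, so the exchange site is not secure. A positional error in either ring gives an isomer of A8 that is hard to remove. The exchange must also occur exactly once in each of two rings, and every arylmagnesium formed has an ortho bromine and can collapse to an aryne. A7 itself is not easily made: the positions meta to the phenol oxygen resist electrophilic bromination and the benzylic carbon para to it invites ipso attack.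
- Comparison: if A7 were in hand and the exchange selective, this road would be as short as the chosen one and gentler at the end. The chosen plan offers positional certainty: every halogen enters at a site with no alternative, and the only selectivity in the key step is iodide against bromide as leaving group.

Key step: step 4

Assumption: both halves are made as one compound up to 14 and joined only in the last step; n-BuLi, iPrMgCl·LiCl, NIS, BBr3 and BrCl2C–CCl2Br are taken as purchased reagents.

**Route**

Step 1
Reactants: 1 veratrole (1,2-dimethoxybenzene)
Product: 3 1,4-dibromo-2,3-dimethoxybenzene, via 3,6-dilithioveratrole 2 (not isolated)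
Conditions: n-BuLi (3 equiv), TMEDA (3 equiv), Et2O/hexane, 0 °C to rt; then BrCl2C–CCl2Br (3 equiv), THF, −78 °C to rt
Reagents that add atoms: 1,2-dibromo-1,1,2,2-tetrachloroethane, BrC(Cl)(Cl)C(Cl)(Cl)Br
Why: Double directed ortho-metalation: each methoxy group directs lithiation to its free ortho position, and the dilithio species is brominated by halophilic attack on the bromine donor. This places bromine ortho to oxygen, where electrophilic bromination (which goes para) would not.

Step 2
Reactants: 3 1,4-dibromo-2,3-dimethoxybenzene
Product: 5 1,4-dibromo-2,3-diiodo-5,6-dimethoxybenzene, via 1,4-dibromo-5-iodo-2,3-dimethoxybenzene 4 (not isolated)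
Conditions: NIS (2.4 equiv), CF3CO2H, cat. CF3SO3H, 0 °C to rt
Reagents that add atoms: N-iodosuccinimide, O=C1CCC(=O)N1I
Why: Electrophilic aromatic iodination with acid-activated NIS; the only two free positions are each para to a methoxy group, so no regiochemical choice exists, and the strongly electrophilic iodine source is chosen for the second, slower substitution next to the first iodine.

Step 3
Reactants: 6 (chloromethyl)isopropoxydimethylsilane
Product: 7 [(isopropoxydimethylsilyl)methyl]magnesium chloride (THF solution, titrated and used directly)
Conditions: Mg turnings, cat. BrCH2CH2Br, THF, reflux then rt
Reagents that add atoms: magnesium, [Mg]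
Why: Oxidative insertion of magnesium into the C–Cl bond gives the standard hydroxymethyl-anion equivalent; the bulky isopropoxy group keeps the Si–O bond from attack by the reagent itself.

Step 4
Reactants: 5 1,4-dibromo-2,3-diiodo-5,6-dimethoxybenzene; 7 [(isopropoxydimethylsilyl)methyl]magnesium chloride
Product: 11 isopropoxydimethyl(2,3,6-tribromo-4,5-dimethoxybenzyl)silane, via (2,5-dibromo-6-iodo-3,4-dimethoxyphenyl)magnesium chloride 8 (not isolated), via 3,6-dibromo-4,5-dimethoxybenzyne 9 (not isolated), via {2,5-dibromo-6-[(isopropoxydimethylsilyl)methyl]-3,4-dimethoxyphenyl}magnesium chloride 10 (not isolated)
Conditions: iPrMgCl·LiCl (1.0 equiv), THF, −78 °C; 7 (3 equiv), slow warming from −78 °C (towards about −30 °C, only until 8 is consumed); recool to −78 °C, BrCl2C–CCl2Br (4 equiv), then 0 °C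
Reagents that add atoms: 1,2-dibromo-1,1,2,2-tetrachloroethane, BrC(Cl)(Cl)C(Cl)(Cl)Br
Why: Iodine–magnesium exchange with iPrMgCl·LiCl at −78 °C is much faster at C–I than at C–Br and should stop after one iodine, because the new C–Mg bond makes the ring too electron-rich for a second exchange, giving 8. On warming with excess 7 present, 8 should lose MgClI across the former C–I/C–Mg pair, iodide being a better leaving group than the bromide on its other side, to give the mirror-symmetric aryne 9. The two flanking C–Br bonds make the strained triple bond more electrophilic, so the modestly nucleophilic α-silyl Grignard 7 adds (carbomagnesiation) to form C1–C7; the two aryne carbons are equivalent, so no regiocontrol is needed, and the carbanion emerging at C2 is stabilised inductively by the C3 bromine. After recooling, halophilic attack of 10 on BrCl2C–CCl2Br forms C2–Br and releases tetrachloroethene. The closest known reaction type is the addition of Grignard reagents to arynes generated from ortho-dihaloarenes by halogen–magnesium exchange, with electrophilic trapping of the new arylmagnesium. No ring closes and no stereocentre is formed. The selectivity needed is that 10 keeps its C3 bromide until the quench; it rests on the iodide/bromide leaving-group gap, on warming only as far as 8 requires, and on recooling before the bromine donor is added. The isopropoxy group shields silicon from the organomagnesium species, and limiting iPrMgCl·LiCl to one equivalent leaves no isopropyl nucleophile to compete with 7 for 9.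

Step 5
Reactants: 11 isopropoxydimethyl(2,3,6-tribromo-4,5-dimethoxybenzyl)silane
Product: 12 (2,3,6-tribromo-4,5-dimethoxyphenyl)methanol
Conditions: 30% H2O2, KF, KHCO3, THF/MeOH, rt
Reagents that add atoms: hydrogen peroxide, OO
Why: Tamao oxidation: hydroperoxide adds to the fluoride-activated alkoxysilane and the benzyl group migrates from silicon to oxygen, converting C7–Si into C7–O; aryl bromides and methyl ethers are inert to these conditions.

Step 6
Reactants: 12 (2,3,6-tribromo-4,5-dimethoxyphenyl)methanol
Product: 14 3,4,6-tribromo-5-(hydroxymethyl)benzene-1,2-diol, via 3,4,6-tribromo-5-(bromomethyl)benzene-1,2-diol 13 (not isolated)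
Conditions: BBr3 (5 equiv), CH2Cl2, −78 °C to rt; ice-water quench; then acetone/H2O (1:1), 40 °C
Reagents that add atoms: water, O
Why: BBr3 cleaves both aryl methyl ethers (Lewis acid–base adduct, bromide attack at methyl) and converts the benzylic alcohol into bromide 13. The para-hydroxybenzyl bromide then solvolyses in aqueous acetone through the para-quinone methide, and the large excess of water holds the equilibrium on the side of alcohol 14.

Step 7
Reactants: 14 3,4,6-tribromo-5-(hydroxymethyl)benzene-1,2-diol (two molecules)
Product: 15 bis(2,3,6-tribromo-4,5-dihydroxybenzyl) ether
Conditions: TsOH·H2O (10 mol %), 1,4-dioxane, 4 Å molecular sieves, 60 °C, under argon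
Reagents that add atoms: none
Why: Acid-catalysed dehydrative self-etherification of a para-hydroxybenzyl alcohol: loss of water gives the cation stabilised by the C4 hydroxyl (protonated para-quinone methide), which is captured by the CH2OH of a second molecule. The ring has no free CH, so C-alkylation is impossible; attack by the hindered, acidic phenols is reversible; the sieves remove water and the solvent cannot form an ether.

**Compound list**

1 | veratrole (1,2-dimethoxybenzene) | COc1ccccc1OC | starting material
2 | 3,6-dilithioveratrole [(2,3-dimethoxy-1,4-phenylene)dilithium] | [Li]c1ccc([Li])c(OC)c1OC | intermediate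
3 | 1,4-dibromo-2,3-dimethoxybenzene | COc1c(Br)ccc(Br)c1OC | intermediate
4 | 1,4-dibromo-5-iodo-2,3-dimethoxybenzene | COc1c(OC)c(Br)c(I)cc1Br | intermediate
5 | 1,4-dibromo-2,3-diiodo-5,6-dimethoxybenzene | COc1c(OC)c(Br)c(I)c(I)c1Br | intermediate
6 | (chloromethyl)isopropoxydimethylsilane | CC(C)O[Si](C)(C)CCl | starting material
7 | [(isopropoxydimethylsilyl)methyl]magnesium chloride | CC(C)O[Si](C)(C)C[Mg]Cl | intermediate
8 | (2,5-dibromo-6-iodo-3,4-dimethoxyphenyl)magnesium chloride | COc1c(OC)c(Br)c([Mg]Cl)c(I)c1Br | intermediate
9 | 3,6-dibromo-4,5-dimethoxybenzyne | COC1=C(Br)C#CC(Br)=C1OC | intermediate
10 | {2,5-dibromo-6-[(isopropoxydimethylsilyl)methyl]-3,4-dimethoxyphenyl}magnesium chloride | COc1c(OC)c(Br)c(C[Si](C)(C)OC(C)C)c([Mg]Cl)c1Br | intermediate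
11 | isopropoxydimethyl(2,3,6-tribromo-4,5-dimethoxybenzyl)silane | COc1c(OC)c(Br)c(C[Si](C)(C)OC(C)C)c(Br)c1Br | intermediate
12 | (2,3,6-tribromo-4,5-dimethoxyphenyl)methanol | COc1c(OC)c(Br)c(CO)c(Br)c1Br | intermediate
13 | 3,4,6-tribromo-5-(bromomethyl)benzene-1,2-diol | Oc1c(O)c(Br)c(CBr)c(Br)c1Br | intermediate
14 | 3,4,6-tribromo-5-(hydroxymethyl)benzene-1,2-diol | Oc1c(O)c(Br)c(CO)c(Br)c1Br | intermediate
15 | bis(2,3,6-tribromo-4,5-dihydroxybenzyl) ether | Oc1c(O)c(Br)c(COCc2c(Br)c(O)c(O)c(Br)c2Br)c(Br)c1Br | target

**Step count and risks**

Total step count: 7. Longest linear sequence: 6 steps (1, 2, 4, 5, 6, 7); step 3 is a one-step branch that supplies 7.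

Step 4 (key step). Two processes are the most likely to fail.
- Premature loss of MgBrCl from 10, or loss of bromide in place of iodide from 8, would open a second aryne that takes up more 7 and gives over-alkylated material. The margin between iodide and bromide expulsion is a matter of temperature and is not absolute.
- Slow capture of 9 by the weakly nucleophilic α-silyl Grignard would let 8 add to 9 (biaryl formation) or let halide return to the aryne.

Fallback without an aryne: it sets out from 4, isolated by running step 2 with one equivalent of NIS. Iodine–magnesium exchange with iPrMgCl·LiCl at −40 °C should give (2,5-dibromo-3,4-dimethoxyphenyl)magnesium chloride F1, which has no iodide to lose. Formylation with DMF would give 2,5-dibromo-3,4-dimethoxybenzaldehyde F2. Electrophilic bromination (Br2, cat. FeBr3, CH2Cl2) at the single free position, para to a methoxy group, would give 2,3,6-tribromo-4,5-dimethoxybenzaldehyde F3. Reduction with NaBH4 in MeOH/THF comes back to the route at 12.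

Step 5. Fluoride- or base-induced cleavage of the benzylic C–Si bond (protodesilylation) may outrun the oxidative migration, because the tribromoaryl ring stabilises the departing benzylic carbanion. Fallback, from 11: the desilylation is carried out on purpose with Bu4NF in wet THF to give 1,2,4-tribromo-5,6-dimethoxy-3-methylbenzene F4. Wohl–Ziegler bromination (NBS, AIBN, PhCF3, reflux) would give 1,2,4-tribromo-3-(bromomethyl)-5,6-dimethoxybenzene F5, and BBr3 in CH2Cl2 demethylates it. The route is rejoined at 13, which is hydrolysed to 14 as in step 6.

Step 7. The dehydration is an equilibrium. Incomplete conversion, reversible O-alkylation of the phenols, re-ionisation of the product under acid and oxidation of the catechol on prolonged heating are the likely losses. Fallback, from 13 (isolated from step 6 before the aqueous acetone stage) and 14: alkylation of the CH2OH group of 14 by the para-hydroxybenzyl bromide 13 in dry 1,4-dioxane with 2,6-di-tert-butyl-4-methylpyridine as acid scavenger. The bromide ionises under neutral conditions and no water has to be removed. This returns directly to 15 and makes no new compound. Halide abstraction with Ag2O or AgOTf is avoided because these would oxidise the catechol.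

Step 2. The second iodination, next to the first iodine on a ring carrying two bromines and two twisted methoxy groups, may stall at 4, and forcing acid may cause halogen migration or ether cleavage. Fallback, from 4: deprotonative magnesiation with TMPMgCl·LiCl in THF at low temperature, at the one remaining C–H between iodine and bromine, should give 8 directly without a second iodine. Grignard reagent 7 is then added, so the route is rejoined at 8 inside step 4 and continues to 11. No new compound is made.

**Further compounds**

F1 | step 4 | (2,5-dibromo-3,4-dimethoxyphenyl)magnesium chloride | COc1c(OC)c(Br)c([Mg]Cl)cc1Br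
F2 | step 4 | 2,5-dibromo-3,4-dimethoxybenzaldehyde | COc1c(OC)c(Br)c(C=O)cc1Br
F3 | step 4 | 2,3,6-tribromo-4,5-dimethoxybenzaldehyde | COc1c(OC)c(Br)c(C=O)c(Br)c1Br
F4 | step 5 | 1,2,4-tribromo-5,6-dimethoxy-3-methylbenzene | COc1c(OC)c(Br)c(C)c(Br)c1Br
F5 | step 5 | 1,2,4-tribromo-3-(bromomethyl)-5,6-dimethoxybenzene | COc1c(OC)c(Br)c(CBr)c(Br)c1Br
F0 | step 7 | none | none
F0 | step 2 | none | none
A1 | alternative 1 | tetraethyl 3,3'-[oxybis(methylene)]dihexanedioate | CCOC(=O)CC(COCC(CC(=O)OCC)CCC(=O)OCC)CCC(=O)OCC
A2 | alternative 1 | diethyl oxalate | CCOC(=O)C(=O)OCC
A3 | alternative 1 | tetraethyl 5,5'-[oxybis(methylene)]bis(2,3-dihydroxycyclohexa-1,3-diene-1,4-dicarboxylate), mixture of stereoisomers | CCOC(=O)C1=C(O)C(O)=C(C(=O)OCC)C(COCC2CC(C(=O)OCC)=C(O)C(O)=C2C(=O)OCC)C1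
A4 | alternative 2 | bis(3-bromoprop-2-yn-1-yl) ether | BrC#CCOCC#CBr
A5 | alternative 2 | 2,5-dibromo-3,4-dimethoxythiophene 1,1-dioxide | COC1=C(Br)S(=O)(=O)C(Br)=C1OC
A6 | alternative 2 | bis(2,3,6-tribromo-4,5-dimethoxybenzyl) ether | COc1c(OC)c(Br)c(COCc2c(Br)c(OC)c(OC)c(Br)c2Br)c(Br)c1Br
A7 | alternative 3 | bis[2,3,5,6-tetrabromo-4-(methoxymethoxy)benzyl] ether | COCOc1c(Br)c(Br)c(COCc2c(Br)c(Br)c(OCOC)c(Br)c2Br)c(Br)c1Br
A8 | alternative 3 | bis[2,3,6-tribromo-5-hydroxy-4-(methoxymethoxy)benzyl] ether | COCOc1c(O)c(Br)c(COCc2c(Br)c(Br)c(OCOC)c(O)c2Br)c(Br)c1Br
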